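## The problem

Compound 13 is a flavone: ring A (C4a to C8a) is fused to the pyranone ring C, which carries ring B at C2. It has no stereocentre, so nothing has to be set or relayed, and the whole difficulty is regiochemical. Four phenolic oxygens must end up different: O4' as a methyl ether, O7 as a sulfate monoester, O5 and O3' free. Ring A has the phloroglucinol pattern, in which O5, O7 and O1 are alike in any symmetrical precursor, so the synthesis must tell O7 from O5 on ring A and from O3' on ring B. The aryl sulfate is the fragile group: protic and Lewis acids remove it, it turns the molecule into a salt, and in the hydrogen sulfate form it catalyses its own solvolysis. It must therefore come late and be followed only by neutral operations. Ring C sets limits of its own, since C2 is a conjugate acceptor that hydroxide opens and the C2–C3 double bond can be reduced. The enabling feature is that C4a lies between C5 and C8a, two carbons that both bear a heteroatom. In a 2,6-difluoro-4-alkoxybenzoyl unit these are identical C–F carbons, so whichever one an enolate oxygen attacks becomes C8a, the other remains as C5 with a fluorine standing in for O5, and the para oxygen, the future O7, is distinct from the outset.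

## Retrosynthesis

**13 back to 11.** The O3'–CH2Ph bond is cut and sodium is exchanged for hydrogen (through the sodium salt 12). A benzyl ether is chosen for O3' because it must survive amide base, alkoxide and CF3CO2H earlier on and must leave under neutral conditions once the sulfate is present. Hydrogenolysis meets both demands, whereas acid-labile or Lewis-acid-labile groups would take the sulfate with them. The forward reaction has to leave the C2–C3 double bond and the S–O bond alone.

**11 back to 9.** The S–O7 bond is cut. Sulfation is placed after all acidic steps because no sulfate would survive CF3CO2H. The diol 9 is far simpler to handle than any sulfated precursor. The forward reaction must choose O7 over O5, and the hydrogen bond from the 5-hydroxyl to the C4 carbonyl provides that choice, while O3' is blocked.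

**9 back to 8 and 7.** The two benzylic C–O bonds of the 4-methoxybenzyl ethers are cut, then the C5–O bond, which leads to the 5-fluoroflavone 7. The oxygen at C5 is delivered as 4-methoxybenzyl oxide, so the same acid step frees O5 and O7 together. Hydroxide itself would open ring C, and benzyl oxide would make O5 inseparable from O3'. The forward substitution needs C5 to be activated by the C4 carbonyl, which it is through C4a.

**7 back to 3 and 5 (key disconnection).** The C8a–O1 and C3–C4 bonds are cut, through the diketone 6. The neighbouring cut at O1–C2 (cyclodehydration of a 2-hydroxyaryl diketone) would need a phloroacetophenone with three hydroxyls protected individually. The cut chosen here needs no phenol on ring A at all: the ring-A partner 3 is symmetrical, its fluorines serve first as the leaving group and then as the placeholder for O5, and O7 is already differentiated. Both precursors are single benzene rings. The forward reaction must acylate the ketone enolate on carbon faster than the ketone condenses with itself, and must then close through oxygen.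

**3 back to 1 and 2; 5 back to 4.** In 3 the ester C–O and ether C–O bonds are cut together, because one alkylation of the hydroxy acid 1 with 4-methoxybenzyl chloride 2 installs both. A 4-methoxybenzyl ester is preferred to a methyl ester for two reasons. It saves a step, and the alkoxide expelled in the Claisen step is the very nucleophile of the following step, so any premature attack on a C–F bond leads to 8 and not to a dead-end methyl ether. Ketone 5 comes from 4 by benzylation.

## Roads not taken

All three alternatives would meet the chosen route at the diol 9 or one deprotection before it. They differ only in how rings A and C are made.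

**Alternative 1:** Ring A is unravelled completely (cuts at C4a–C8a and O1–C2) to the open-chain methyl 9-[3-(benzyloxy)-4-methoxyphenyl]-3,5,7,9-tetraoxononanoate A1.
- Forward step: a Claisen condensation of the methylene between the future C4 and C5 carbonyls onto the ester carbon gives the acylphloroglucinol 1-[3-(benzyloxy)-4-methoxyphenyl]-3-(2,4,6-trihydroxyphenyl)propane-1,3-dione A2. Either ortho hydroxyl of A2 then condenses with the aryl ketone to give 3'-(benzyloxy)-5,7-dihydroxy-4'-methoxyflavone A3, which is identical with 9.
- Merits: two rings form in one operation, ring A needs no protecting group and no fluorine, and A3 arrives without the 4-methoxybenzyl steps. If A1 were in hand this road would be shorter than the chosen one by about two steps.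
- Weak points: A1 must be built by several successive polyanion acylations from 5, it exists as a mixture of enol forms and cannot be stored. It also has competing cyclisation modes: aldol closure onto the C4 or C2 carbonyl gives resorcinol-type rings, and closure of an enol oxygen onto the ester gives pyranones. Which mode wins depends on counter-ion and medium and cannot be predicted for this substitution pattern.
- Comparison: the chosen plan has more protecting-group steps. Against that it sets two stable one-step precursors and a ring closure that has a single regiochemical outcome.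

**Alternative 2:** Four bonds of ring A are cut (C8–C8a, C7–C8, C5–C6, C4a–C5), giving the pyranone 2-[3-(benzyloxy)-4-methoxyphenyl]-6-(2-diazoacetyl)-4H-pyran-4-one A4 and (triisopropylsilyloxy)ethyne A5.
- Forward step: irradiation triggers a Wolff rearrangement, the ketene adds to A5 in a [2+2] sense, and heating brings about four-electron ring opening and six-electron ring closure onto the pyranone double bond. Tautomerisation gives 3'-(benzyloxy)-5-hydroxy-4'-methoxy-7-[(triisopropylsilyl)oxy]flavone A6.
- Merits: the mechanism fixes the substitution pattern, and O5 and O7 are different from the moment ring A exists (free chelated hydroxyl against silyl ether). That differentiation is as good as the one in the chosen plan.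
- Weak points: A4 needs a 6-aryl-4-oxopyran-2-carboxylic acid and a hazardous diazoalkane acylation, roughly five to six steps from 5. A5 is a sensitive alkyne. The 4-pyranone chromophore has photochemistry of its own. The final electrocyclisation must engage an electron-poor, cross-conjugated pyranone double bond, for which this benzannulation has no close precedent.
- Comparison: desilylation of A6 only leads back to 9, so the extra length buys nothing. The chosen plan reaches the same O5/O7 distinction (fluorine against ether) with ordinary reagents in three steps to 7.

**Alternative 3:** The cuts are at O1–C8a, C4–C4a and O1–C2. The partners are 3,5-bis(methoxymethoxy)-2-(trimethylsilyl)phenyl trifluoromethanesulfonate A7 and 3-[3-(benzyloxy)-4-methoxyphenyl]prop-2-ynoic acid A8.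
- Forward step: fluoride releases 3,5-bis(methoxymethoxy)benzyne A9. The carboxylate oxygen of A8 adds to the aryne carbon remote from the flanking ether, the aryl anion next to that ether attacks the carboxyl carbon, and collapse of the four-membered adduct moves the acyl group to carbon. The phenoxide so formed adds to the alkyne terminus (6-endo-dig) to give 3'-(benzyloxy)-4'-methoxy-5,7-bis(methoxymethoxy)flavone A10.
- Merits: the step is convergent and runs at ambient temperature under nearly neutral conditions, milder than the chosen key step. The inductive effect of the flanking ether polarises A9 in the required sense.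
- Weak points: A7 needs about five steps, including desymmetrisation of a tri-oxygenated benzene, directed silylation and triflation. A8 needs two or three more. The insertion competes with plain O-arylation of the acid followed by protonation, and with reactions of A9 at the alkyne. O5 and O7 emerge under the same protecting group, so acid deprotection of A10 again gives 9 with no gain in differentiation.
- Comparison: the chosen plan has the harsher key step but is about half as long. Its regiochemistry rests on symmetry, where this road relies on a polarisation effect.

Key step: step 3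

Assumption: the free hydrogen sulfate form drawn for the target is taken as the compound wanted. Because aryl hydrogen sulfates solvolyse under their own acidity, the sulfate is carried as its sodium salt and protonated only in the last operation, cold and in dilute solution.

## Route

Step 1
Reactants: 1 2,6-difluoro-4-hydroxybenzoic acid; 2 4-methoxybenzyl chloride
Product: 3 4-methoxybenzyl 2,6-difluoro-4-[(4-methoxybenzyl)oxy]benzoate
Conditions: 2 (2.3 equiv), K2CO3 (3 equiv), DMF, 60 °C
Reagents that add atoms: none
Why: Williamson etherification of the phenoxide and SN2 alkylation of the carboxylate occur under the same conditions; carboxylate alkylation takes place at the benzylic carbon of 2 and is therefore indifferent to the two ortho fluorines.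

Step 2
Reactants: 4 1-(3-hydroxy-4-methoxyphenyl)ethanone
Product: 5 1-[3-(benzyloxy)-4-methoxyphenyl]ethanone
Conditions: BnBr, K2CO3, acetone, reflux
Reagents that add atoms: benzyl bromide, BrCc1ccccc1
Why: Williamson ether synthesis on the only acidic site; K2CO3 in acetone does not enolise the methyl ketone to a useful extent, so C-alkylation is not expected.

Step 3
Reactants: 3 4-methoxybenzyl 2,6-difluoro-4-[(4-methoxybenzyl)oxy]benzoate; 5 1-[3-(benzyloxy)-4-methoxyphenyl]ethanone
Product: 7 3'-(benzyloxy)-5-fluoro-4'-methoxy-7-[(4-methoxybenzyl)oxy]flavone, via 1,3-diketone 6 (not isolated)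
Conditions: 5, LiN(SiMe3)2 (2.5 equiv), THF, −78 °C; then 3, −78 → 0 °C; AcOH, concentrate; K2CO3, DMF, 80 °C
Reagents that add atoms: none
Why: LiN(SiMe3)2 converts 5 fully into its lithium enolate, which adds to the ester carbonyl of 3; collapse of the tetrahedral adduct expels 4-methoxybenzyl oxide and forms C3–C4 (crossed Claisen condensation), and the second equivalent of base holds the product as the enolate of 6, which makes the acylation irreversible. The ortho fluorines raise the electrophilicity of the ester inductively without shielding it, and 3 has no α-hydrogen, so only the ketone can act as donor. After neutralisation and the change to K2CO3 in DMF, the enolate oxygen on the future C2 adds to an ortho C–F carbon, the Meisenheimer anion is delocalised through C4a into the C4 carbonyl, and loss of fluoride forms C8a–O1 and closes ring C (intramolecular nucleophilic aromatic substitution, the known route from ortho-fluorobenzoyl 1,3-diketones to chromones). The closure is six-membered and formally 6-endo-trig on the C4a–C8a double bond of the aryl ketone (a vinylogous addition–elimination); attack through C3 would need a four-membered ring, so the ambident enolate can react only through oxygen. The two C–F carbons are interchanged by rotation about the C4–C4a bond, so only one flavone can form and the remaining fluorine necessarily stands at C5. No stereocentre is created. The 4-methoxybenzyl ether is meta to both fluorines and so does not oppose the substitution, and both benzylic ethers are inert to the two bases. Any displacement of the C5 fluorine by the liberated 4-methoxybenzyl alcohol gives 8, the product of step 4, and costs no material.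

Step 4
Reactants: 7 3'-(benzyloxy)-5-fluoro-4'-methoxy-7-[(4-methoxybenzyl)oxy]flavone
Product: 8 3'-(benzyloxy)-4'-methoxy-5,7-bis[(4-methoxybenzyl)oxy]flavone
Conditions: 4-MeOC6H4CH2OH (1.5 equiv), NaH (1.4 equiv), DMF, 0 → 50 °C
Reagents that add atoms: 4-methoxybenzyl alcohol, COc1ccc(CO)cc1
Why: Nucleophilic aromatic substitution by addition–elimination; C5 is ortho to C4a and the anionic adduct is stabilised by the C4 carbonyl, fluoride is the best leaving group for this mechanism, and the C7 ether is meta to C5. Addition of the alkoxide at C2 is reversible and unproductive, whereas loss of fluoride is not.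

Step 5
Reactants: 8 3'-(benzyloxy)-4'-methoxy-5,7-bis[(4-methoxybenzyl)oxy]flavone
Product: 9 3'-(benzyloxy)-5,7-dihydroxy-4'-methoxyflavone
Conditions: CF3CO2H, anisole (10 equiv), CH2Cl2, 0 °C → rt
Reagents that add atoms: none
Why: Acidolysis of 4-methoxybenzyl aryl ethers through the stabilised 4-methoxybenzyl cation, which excess anisole intercepts by Friedel–Crafts alkylation before it can attack C6 or C8; the unsubstituted benzyl ether at O3' does not ionise under these conditions.

Step 6
Reactants: 9 3'-(benzyloxy)-5,7-dihydroxy-4'-methoxyflavone
Product: 11 sodium 3'-(benzyloxy)-5-hydroxy-4'-methoxyflavon-7-yl sulfate, via pyridinium sulfate 10 (not isolated)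
Conditions: SO3·pyridine (2 equiv), pyridine, rt; aq NaHCO3; C18 chromatography
Reagents that add atoms: sulfur trioxide–pyridine complex, O=S(=O)=O.c1ccncc1; sodium hydrogencarbonate, [Na+].OC([O-])=O
Why: O-sulfation of a phenol with an SO3–amine complex; the 7-hydroxyl is the acidic, unhindered one, the 5-hydroxyl is tied up in a hydrogen bond to the C4 carbonyl and is the least reactive hydroxyl of a flavone, and O3' is blocked. NaHCO3 exchanges pyridinium for sodium, so no pyridine, an inhibitor of benzyl ether hydrogenolysis, is carried into step 7.

Step 7
Reactants: 11 sodium 3'-(benzyloxy)-5-hydroxy-4'-methoxyflavon-7-yl sulfate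
Product: 13 5,3'-dihydroxy-4'-methoxyflavon-7-yl hydrogen sulfate (luteolin 4'-methyl ether 7-sulfate), via debenzylated sodium salt 12 (not isolated)
Conditions: H2 (1 atm), Pd/C (10% palladium on carbon), MeOH/H2O, rt; filter; HCl (1.0 equiv), 0 °C; C18 desalting, freeze-drying
Reagents that add atoms: none
Why: Catalytic hydrogenolysis of an aryl benzyl ether; the sulfate monoester anion and the flavone C2–C3 double bond are not attacked at ambient pressure and temperature. One equivalent of cold acid then protonates the salt, and the sodium chloride is washed off the reversed phase.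

## Compound list

1 | 2,6-difluoro-4-hydroxybenzoic acid | O=C(O)c1c(F)cc(O)cc1F | starting material
2 | 4-methoxybenzyl chloride | COc1ccc(CCl)cc1 | starting material
3 | 4-methoxybenzyl 2,6-difluoro-4-[(4-methoxybenzyl)oxy]benzoate | COc1ccc(COC(=O)c2c(F)cc(OCc3ccc(OC)cc3)cc2F)cc1 | intermediate
4 | 1-(3-hydroxy-4-methoxyphenyl)ethanone | CC(=O)c1ccc(OC)c(O)c1 | starting material
5 | 1-[3-(benzyloxy)-4-methoxyphenyl]ethanone | CC(=O)c1ccc(OC)c(OCc2ccccc2)c1 | intermediate
6 | 1-[3-(benzyloxy)-4-methoxyphenyl]-3-{2,6-difluoro-4-[(4-methoxybenzyl)oxy]phenyl}propane-1,3-dione | COc1ccc(C(=O)CC(=O)c2c(F)cc(OCc3ccc(OC)cc3)cc2F)cc1OCc1ccccc1 | intermediate (not isolated)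
7 | 3'-(benzyloxy)-5-fluoro-4'-methoxy-7-[(4-methoxybenzyl)oxy]flavone | COc1ccc(-c2cc(=O)c3c(F)cc(OCc4ccc(OC)cc4)cc3o2)cc1OCc1ccccc1 | intermediate
8 | 3'-(benzyloxy)-4'-methoxy-5,7-bis[(4-methoxybenzyl)oxy]flavone | COc1ccc(-c2cc(=O)c3c(OCc4ccc(OC)cc4)cc(OCc4ccc(OC)cc4)cc3o2)cc1OCc1ccccc1 | intermediate
9 | 3'-(benzyloxy)-5,7-dihydroxy-4'-methoxyflavone | COc1ccc(-c2cc(=O)c3c(O)cc(O)cc3o2)cc1OCc1ccccc1 | intermediate
10 | pyridinium 3'-(benzyloxy)-5-hydroxy-4'-methoxyflavon-7-yl sulfate | COc1ccc(-c2cc(=O)c3c(O)cc(OS(=O)(=O)[O-])cc3o2)cc1OCc1ccccc1.c1cc[nH+]cc1 | intermediate (not isolated)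
11 | sodium 3'-(benzyloxy)-5-hydroxy-4'-methoxyflavon-7-yl sulfate | COc1ccc(-c2cc(=O)c3c(O)cc(OS(=O)(=O)[O-])cc3o2)cc1OCc1ccccc1.[Na+] | intermediate
12 | sodium 5,3'-dihydroxy-4'-methoxyflavon-7-yl sulfate | COc1ccc(-c2cc(=O)c3c(O)cc(OS(=O)(=O)[O-])cc3o2)cc1O.[Na+] | intermediate (not isolated)
13 | 5,3'-dihydroxy-4'-methoxyflavon-7-yl hydrogen sulfate (luteolin 4'-methyl ether 7-sulfate) | COc1ccc(-c2cc(=O)c3c(O)cc(OS(=O)(=O)O)cc3o2)cc1O | target

## Step count and weak points

Total: 7 steps. Longest linear sequence: 6 steps (steps 1, 3, 4, 5, 6, 7 from 1; equally steps 2 to 7 from 4).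

**Step 3 (key step).** The Claisen acylation may stall, because the ester carbonyl of 3 is conjugated with the para oxygen and the ketone enolate can instead condense with unreacted ketone. The ring closure may also be slow if the chelated diketone enolate is a poor oxygen nucleophile. The fallback separates the two events and uses a stronger acyl donor. It sets out from 3:
- Saponification (LiOH, THF/H2O) gives 2,6-difluoro-4-[(4-methoxybenzyl)oxy]benzoic acid F1.
- 1,1'-Carbonyldiimidazole in THF converts F1 into (1H-imidazol-1-yl){2,6-difluoro-4-[(4-methoxybenzyl)oxy]phenyl}methanone F2 under neutral conditions, which spare the acid-sensitive ether.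
- The lithium enolate of 5 (LiN(SiMe3)2, THF, −78 °C) is C-acylated by F2 to give the diketone 6, this time isolated.
- K2CO3 in DMF at 80 °C closes ring C, and the fallback rejoins the route at 7.

**Step 4.** Substitution at C5 may be slow, because the C4 carbonyl is a vinylogous ester weakened further by the C7 and O1 donors. Forcing conditions invite conjugate addition of the alkoxide at C2 and opening of ring C. The fallback moves the substitution ahead of ring formation, where a true ester activates the ring and no pyranone is exposed. It sets out from 3:
- 4-MeOC6H4CH2ONa (1.0 equiv, THF, 0 °C) should replace one fluorine to give 4-methoxybenzyl 2-fluoro-4,6-bis[(4-methoxybenzyl)oxy]benzoate F3. Transesterification is degenerate because ester and nucleophile carry the same group.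
- The protocol of step 3 with 5 then gives 1-[3-(benzyloxy)-4-methoxyphenyl]-3-{2-fluoro-4,6-bis[(4-methoxybenzyl)oxy]phenyl}propane-1,3-dione F4.
- F4 closes onto its single remaining C–F carbon, and the fallback rejoins the route at 8.

**Step 6.** Regiocontrol may be incomplete: O5 may be sulfated as well once excess reagent is needed to drive O7 to completion, or neutral 9 may remain and prove hard to separate from the ionic product. The fallback makes O7 the only free hydroxyl. It sets out from 7:
- PhCH2ONa (benzyl alcohol, NaH, DMF) displaces the fluoride to give 5,3'-bis(benzyloxy)-4'-methoxy-7-[(4-methoxybenzyl)oxy]flavone F5.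
- Oxidative cleavage with 2,3-dichloro-5,6-dicyano-1,4-benzoquinone in CH2Cl2/H2O removes only the 4-methoxybenzyl ether and gives 5,3'-bis(benzyloxy)-7-hydroxy-4'-methoxyflavone F6.
- SO3·pyridine gives pyridinium 5,3'-bis(benzyloxy)-4'-methoxyflavon-7-yl sulfate F7, and NaHCO3 converts it into sodium 5,3'-bis(benzyloxy)-4'-methoxyflavon-7-yl sulfate F8.
- Hydrogenolysis of both benzyl ethers (H2, Pd/C) rejoins the route at 12.

**Step 7.** Hydrogenolysis of the ionic, sparingly soluble substrate may be slow, and prolonged exposure risks partial saturation of the C2–C3 double bond. The sulfate may also be lost by acid-catalysed solvolysis while the free acid is concentrated. The fallback carries the sulfate as a neutral diester that can be purified on silica and unmasks it together with O3'. It sets out from 9: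
- 2,2,2-Trichloroethyl chlorosulfate with Et3N and 4-(dimethylamino)pyridine in THF at 0 °C gives 3'-(benzyloxy)-5-hydroxy-4'-methoxyflavon-7-yl 2,2,2-trichloroethyl sulfate F9.
- Transfer hydrogenolysis (HCO2NH4, Pd/C, MeOH) removes the trichloroethyl group by reductive fragmentation and the benzyl group in the same operation, giving ammonium 5,3'-dihydroxy-4'-methoxyflavon-7-yl sulfate F10.
- Cold protonation as in step 7 rejoins the route at 13.

## Further compounds

F1 | step 3 | 2,6-difluoro-4-[(4-methoxybenzyl)oxy]benzoic acid | COc1ccc(COc2cc(F)c(C(=O)O)c(F)c2)cc1
F2 | step 3 | (1H-imidazol-1-yl){2,6-difluoro-4-[(4-methoxybenzyl)oxy]phenyl}methanone | COc1ccc(COc2cc(F)c(C(=O)n3ccnc3)c(F)c2)cc1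
F3 | step 4 | 4-methoxybenzyl 2-fluoro-4,6-bis[(4-methoxybenzyl)oxy]benzoate | COc1ccc(COC(=O)c2c(F)cc(OCc3ccc(OC)cc3)cc2OCc2ccc(OC)cc2)cc1
F4 | step 4 | 1-[3-(benzyloxy)-4-methoxyphenyl]-3-{2-fluoro-4,6-bis[(4-methoxybenzyl)oxy]phenyl}propane-1,3-dione | COc1ccc(C(=O)CC(=O)c2c(F)cc(OCc3ccc(OC)cc3)cc2OCc2ccc(OC)cc2)cc1OCc1ccccc1
F5 | step 6 | 5,3'-bis(benzyloxy)-4'-methoxy-7-[(4-methoxybenzyl)oxy]flavone | COc1ccc(-c2cc(=O)c3c(OCc4ccccc4)cc(OCc4ccc(OC)cc4)cc3o2)cc1OCc1ccccc1
F6 | step 6 | 5,3'-bis(benzyloxy)-7-hydroxy-4'-methoxyflavone | COc1ccc(-c2cc(=O)c3c(OCc4ccccc4)cc(O)cc3o2)cc1OCc1ccccc1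
F7 | step 6 | pyridinium 5,3'-bis(benzyloxy)-4'-methoxyflavon-7-yl sulfate | COc1ccc(-c2cc(=O)c3c(OCc4ccccc4)cc(OS(=O)(=O)[O-])cc3o2)cc1OCc1ccccc1.c1cc[nH+]cc1
F8 | step 6 | sodium 5,3'-bis(benzyloxy)-4'-methoxyflavon-7-yl sulfate | COc1ccc(-c2cc(=O)c3c(OCc4ccccc4)cc(OS(=O)(=O)[O-])cc3o2)cc1OCc1ccccc1.[Na+]
F9 | step 7 | 3'-(benzyloxy)-5-hydroxy-4'-methoxyflavon-7-yl 2,2,2-trichloroethyl sulfate | COc1ccc(-c2cc(=O)c3c(O)cc(OS(=O)(=O)OCC(Cl)(Cl)Cl)cc3o2)cc1OCc1ccccc1
F10 | step 7 | ammonium 5,3'-dihydroxy-4'-methoxyflavon-7-yl sulfate | COc1ccc(-c2cc(=O)c3c(O)cc(OS(=O)(=O)[O-])cc3o2)cc1O.[NH4+]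
A1 | alternative 1 | methyl 9-[3-(benzyloxy)-4-methoxyphenyl]-3,5,7,9-tetraoxononanoate | COC(=O)CC(=O)CC(=O)CC(=O)CC(=O)c1ccc(OC)c(OCc2ccccc2)c1
A2 | alternative 1 | 1-[3-(benzyloxy)-4-methoxyphenyl]-3-(2,4,6-trihydroxyphenyl)propane-1,3-dione | COc1ccc(C(=O)CC(=O)c2c(O)cc(O)cc2O)cc1OCc1ccccc1
A3 | alternative 1 | 3'-(benzyloxy)-5,7-dihydroxy-4'-methoxyflavone (identical with 9) | COc1ccc(-c2cc(=O)c3c(O)cc(O)cc3o2)cc1OCc1ccccc1
A4 | alternative 2 | 2-[3-(benzyloxy)-4-methoxyphenyl]-6-(2-diazoacetyl)-4H-pyran-4-one | COc1ccc(-c2cc(=O)cc(C(=O)C=[N+]=[N-])o2)cc1OCc1ccccc1
A5 | alternative 2 | (triisopropylsilyloxy)ethyne | C#CO[Si](C(C)C)(C(C)C)C(C)C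
A6 | alternative 2 | 3'-(benzyloxy)-5-hydroxy-4'-methoxy-7-[(triisopropylsilyl)oxy]flavone | COc1ccc(-c2cc(=O)c3c(O)cc(O[Si](C(C)C)(C(C)C)C(C)C)cc3o2)cc1OCc1ccccc1
A7 | alternative 3 | 3,5-bis(methoxymethoxy)-2-(trimethylsilyl)phenyl trifluoromethanesulfonate | COCOc1cc(OCOC)c([Si](C)(C)C)c(OS(=O)(=O)C(F)(F)F)c1
A8 | alternative 3 | 3-[3-(benzyloxy)-4-methoxyphenyl]prop-2-ynoic acid | COc1ccc(C#CC(=O)O)cc1OCc1ccccc1
A9 | alternative 3 | 3,5-bis(methoxymethoxy)benzyne | COCOC1=CC(OCOC)=CC#C1
A10 | alternative 3 | 3'-(benzyloxy)-4'-methoxy-5,7-bis(methoxymethoxy)flavone | COc1ccc(-c2cc(=O)c3c(OCOC)cc(OCOC)cc3o2)cc1OCc1ccccc1
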